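The data were generated by integration with made-up constants.

At 10 d you need one number from this flask: monomer in chains divided by chains begun.

| flask | free monomer | pre-initiator | remark | time |
|---|---|---|---|---|
| north | 1 M (fed, over 3.0 d) | 5 mM | run made earlier; the fed solution adds 0.25 times the starting volume |  |
| south-east | 1 M (fed, over 3.0 d) | 7.5 mM | run made earlier; the fed solution adds 0.25 times the starting volume |  |
| west | 1.5 M (fed, over 3.0 d) | 10 mM | run made earlier; the fed solution adds 0.25 times the starting volume |  |
| flask | 1.0 M (fed, over 3.0 d) | 10 mM | the fed solution adds 0.25 times the starting volume | 10 d |

| run | time / d | monomer in chains / % | free monomer / % |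
|---|---|---|---|
| north | 0.833 | 0 | 26 |
| north | 1.67 | 0 | 53 |
| north | 4.00 | 33 | 64 |
| north | 10.0 | 88 | 12 |
| south-east | 1.25 | 4 | 37 |
| south-east | 4.00 | 43 | 57 |
| south-east | 6.00 | 76 | 28 |
| south-east | 10.0 | 95 | 4 |
| west | 0.833 | 0 | 29 |
| west | 1.67 | 4 | 52 |
| west | 4.00 | 59 | 41 |
| west | 10.0 | 103 | 3 |

(each reading ± 2 percentage points)

- charges are per starting volume, the dose included; the dosed solution carries all of it
- the average divides the monomer in chains by the number of chains begun, living and dead together
- the earlier runs were read with a standard deviation of 2 percentage points
- the earlier runs do not show the number of chains; that part of a forecast is a guess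
- percentages count the whole charge, also what has not yet gone in

- whether the average number of monomer units in a chain (chains begun, living or dead) reaches 70 by 10 d (yes / no)
- average number of monomer units in a chain (chains begun, living or dead) at 10 d

The flask has 100 as its charge ratio, [free monomer] over [pre-initiator], both as charged per starting volume. If a pre-initiator begins one chain at most, then

length = charge ratio × share in chains ÷ share of the pre-initiator begun (the initiator efficiency),

and setting that last share to one gives a floor.

The south-east run is this flask with less pre-initiator, 7.5 mM against 10 mM. More pre-initiator put more monomer into chains at 10.0 d, 88% in the north run against 95% in the south-east run, so as an estimate you can expect the flask to reach at least the south-east share: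

south-east floor = 133 × 95% = 127

flask floor = 100 × 95% = 95.0

From the south-east run to this flask the ratio falls by a factor 1.33, while the share in chains can rise by a factor of 1.05 before the charge is used up. So the flask's floor lies below the south-east floor, yet above 70, and your answer is yes. The readings show no count of chains, so your figure for the length stays this floor.

The forecast says yes, with 150 (105 to 210), a range that starts above your floor, holding that “about 60% is activated by 10 d”. The flask gives yes, with an average of 139, above your floor.

    free monomer + initiator → living end + monomer in chains (k = 0.0280 M⁻¹ h⁻¹)
    free monomer + living end → monomer in chains + living end, rate k2*[living end]*[free monomer] (k = 5.00 M⁻¹ h⁻¹)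
    living end + monomer in chains → dead end (k = 0.00550 M⁻¹ h⁻¹)
    pre-initiator → initiator (k = 0.0280 h⁻¹)

With 97.1% in chains and the ratio 100, that average means 69.9% of the pre-initiator charge has begun chains. At 10.0 d free monomer goes into growing chains 240 times as fast as into beginning new ones. That figure already stood at 220 at 3.87 d, and the average had passed 70 at 3.09 d, with 28.2% of the free monomer reacted.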